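**Retrosynthetic overview**
- Labels: unit 1 = the 3,4-diarylchroman (C2, C3, C4), unit 2 = the 3-arylchroman (C2'', C3'', C4''), hub = the central methoxy/hydroxy benzene.
- Target ⇐ hydrogenolysis of five benzyl ethers ⇐ lactol deoxygenation ⇐ iridium-catalysed asymmetric hydrogenation of a lactol–chromene (sets C3'').
- Key disconnection: both pyran rings at once. A hub dilithio reagent (aryl carbon and α-styryl carbon) adds to two molecules of one o-Boc-salicylaldehyde, giving two o-quinone methides. The vinyl one closes by oxa-6π to the unit 2 chromene; the aryl one is trapped by a chiral B-ring enamine in a [4+2] that sets C3 and C4 of unit 1.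
- Building blocks: hub dibromide ⇐ 3-hydroxy-5-methoxybenzaldehyde; enamine ⇐ 2,3-dihydroxy-4-methoxybenzaldehyde and (R)-diphenylprolinol TMS ether; carbonate ⇐ 4-(benzyloxy)-2-hydroxybenzaldehyde.
- Ring order: all four benzene rings are bought; the two pyran rings form together in step 10.

Assumption: the target is the (3R,4S,3''R) isomer of the SMILES (3,4-trans in unit 1); the antipode of the iridium ligand in step 11 is fixed by a model run so that it gives R at C3''.

**Step 1**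
Reactants: 1 3-hydroxy-5-methoxybenzaldehyde
Product: 2 2-bromo-5-hydroxy-3-methoxybenzaldehyde
Conditions: NBS (1.0 equiv), MeCN, −20 → 0 °C
Reagents that add atoms: N-bromosuccinimide BrN1C(=O)CCC1=O
Why: Electrophilic aromatic bromination; the free phenol directs para, to the position that is also ortho to OMe (as 3-hydroxybenzaldehyde gives 2-bromo-5-hydroxybenzaldehyde), and the minor ortho isomer is removed by crystallisation.

**Step 2**
Reactants: 2 2-bromo-5-hydroxy-3-methoxybenzaldehyde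
Product: 3 5-(benzyloxy)-2-bromo-3-methoxybenzaldehyde
Conditions: BnBr (1.1 equiv), K2CO3, DMF, rt
Reagents that add atoms: benzyl bromide BrCc1ccccc1
Why: Williamson ether synthesis on the only phenol.

**Step 3**
Reactants: 3 5-(benzyloxy)-2-bromo-3-methoxybenzaldehyde
Product: 4 5-(benzyloxy)-2-bromo-1-ethynyl-3-methoxybenzene
Conditions: Ohira–Bestmann reagent (1.3 equiv), K2CO3 (2 equiv), MeOH, rt
Reagents that add atoms: dimethyl (1-diazo-2-oxopropyl)phosphonate CC(=O)C(=[N+]=[N-])P(=O)(OC)OC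
Why: Seyferth–Gilbert homologation (Ohira–Bestmann variant) turns the aryl aldehyde into the terminal alkyne under mild base that leaves the aryl bromide and benzyl ether alone.

**Step 4**
Reactants: 4 5-(benzyloxy)-2-bromo-1-ethynyl-3-methoxybenzene
Product: 6 5-(benzyloxy)-2-bromo-1-(1-bromoethenyl)-3-methoxybenzene, via alkenylalane 5 (not isolated)
Conditions: NiCl2(dppp) (3 mol%), i-Bu2AlH (1.3 equiv), THF, 0 → 22 °C; then NBS (1.5 equiv), 0 °C
Reagents that add atoms: N-bromosuccinimide BrN1C(=O)CCC1=O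
Why: Nickel-catalysed α-selective hydroalumination of an aryl acetylene (dppp ligand) followed by bromodealumination gives the 1-bromovinyl arene; the hindered, electron-rich aryl C–Br bond is expected to be slow towards the nickel catalyst.

**Step 5**
Reactants: 7 4-(benzyloxy)-2-hydroxybenzaldehyde
Product: 8 tert-butyl 5-(benzyloxy)-2-formylphenyl carbonate
Conditions: Boc2O (1.2 equiv), DMAP (5 mol%), i-Pr2NEt, THF, 0 °C → rt
Reagents that add atoms: di-tert-butyl dicarbonate CC(C)(C)OC(=O)OC(=O)OC(C)(C)C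
Why: DMAP-catalysed O-acylation gives the aryl tert-butyl carbonate, the latent o-quinone methide precursor.

**Step 6**
Reactants: 9 2,3-dihydroxy-4-methoxybenzaldehyde
Product: 10 2,3-bis(benzyloxy)-4-methoxybenzaldehyde
Conditions: BnBr (2.3 equiv), K2CO3, DMF, 60 °C
Reagents that add atoms: benzyl bromide BrCc1ccccc1
Why: Double Williamson ether synthesis; heating is needed for the hydrogen-bonded 2-OH.

**Step 7**
Reactants: 10 2,3-bis(benzyloxy)-4-methoxybenzaldehyde
Product: 11 2,3-bis(benzyloxy)-4-methoxy-1-(2-methoxyethenyl)benzene (E/Z mixture)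
Conditions: MeOCH2PPh3Cl (1.4 equiv), KOtBu, THF, 0 °C → rt
Reagents that add atoms: (methoxymethyl)triphenylphosphonium chloride COC[P+](c1ccccc1)(c1ccccc1)c1ccccc1.[Cl-]
Why: Wittig methoxymethylenation for one-carbon homologation; the alkene geometry is irrelevant because the enol ether is hydrolysed next.

**Step 8**
Reactants: 11 2,3-bis(benzyloxy)-4-methoxy-1-(2-methoxyethenyl)benzene
Product: 12 [2,3-bis(benzyloxy)-4-methoxyphenyl]acetaldehyde
Conditions: 1 M HCl, THF, 40 °C; used crude at once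
Reagents that add atoms: water O
Why: Acid hydrolysis of the enol ether gives the arylacetaldehyde; benzyl ethers survive dilute acid.

**Step 9**
Reactants: 12 [2,3-bis(benzyloxy)-4-methoxyphenyl]acetaldehyde; 13 (R)-2-[diphenyl(trimethylsilyloxy)methyl]pyrrolidine
Product: 14 (R)-1-{(E)-2-[2,3-bis(benzyloxy)-4-methoxyphenyl]ethenyl}-2-[diphenyl(trimethylsilyloxy)methyl]pyrrolidine
Conditions: 13 (1.0 equiv), MS 4 Å, CH2Cl2, rt; filtered, concentrated, used directly
Reagents that add atoms: none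
Why: Condensation of an arylacetaldehyde with a diarylprolinol silyl ether gives the conjugated E, s-trans enamine, as known for the phenylacetaldehyde enamine of this amine.

**Step 10 (key step)**
Reactants: 6 5-(benzyloxy)-2-bromo-1-(1-bromoethenyl)-3-methoxybenzene; 8 tert-butyl 5-(benzyloxy)-2-formylphenyl carbonate; 14 (R)-1-{(E)-2-[2,3-bis(benzyloxy)-4-methoxyphenyl]ethenyl}-2-[diphenyl(trimethylsilyloxy)methyl]pyrrolidine
Product: 18 (3R,4S)-7-(benzyloxy)-4-{4-(benzyloxy)-2-[7-(benzyloxy)-2H-chromen-3-yl]-6-methoxyphenyl}-3-[2,3-bis(benzyloxy)-4-methoxyphenyl]chroman-2-ol (anomer mixture), via dilithio reagent 15 (not isolated), via bis(o-quinone methide) 16 (not isolated), via aminal 17 (not isolated)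
Conditions: t-BuLi (4.2 equiv), Et2O, −78 °C; 8 (2.1 equiv), −78 °C; 14 (1.5 equiv) then MgBr2·OEt2 (2.5 equiv), −78 °C → rt; 0.5 M HCl, THF, 0 °C
Reagents that add atoms: water O
Why: Proposed new method: double Br/Li exchange gives a 1,4-dilithio reagent whose aryl and α-styryl carbanions add to two molecules of 8; with MgBr2 each alkoxide takes over the Boc group and the phenoxide expels tert-butyl carbonate to give two o-quinone methides; the vinyl-substituted one closes by oxa-6π electrocyclisation to the 2H-chromene (pyran ring of unit 2), while the aryl-substituted one has no internal partner and is captured by enamine 14 in an endo inverse-electron-demand hetero-Diels–Alder reaction (pyran ring of unit 1), then hydrolysed to the lactol; the CPh2OTMS group of the (R)-pyrrolidine blocks one face of the E-enamine so that C3 forms as R, and the endo (amine) approach to the E-o-quinone methide puts the two aryl groups trans so that C4 is S; closest known reactions are o-quinone methide generation from o-OBoc salicylaldehydes and organometallics with enol ether trapping, chromene formation from vinyl o-quinone methides, and diarylprolinol silyl ether enamine additions to o-quinone methides giving trans-3,4-disubstituted chroman-2-ols.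

**Step 11**
Reactants: 18 (3R,4S)-7-(benzyloxy)-4-{4-(benzyloxy)-2-[7-(benzyloxy)-2H-chromen-3-yl]-6-methoxyphenyl}-3-[2,3-bis(benzyloxy)-4-methoxyphenyl]chroman-2-ol
Product: 19 (3R,4S)-7-(benzyloxy)-4-{4-(benzyloxy)-2-[(3R)-7-(benzyloxy)chroman-3-yl]-6-methoxyphenyl}-3-[2,3-bis(benzyloxy)-4-methoxyphenyl]chroman-2-ol (anomer mixture)
Conditions: [Ir(cod)(L)]BArF (2 mol%; L = t-Bu-PHOX, antipode per model run; BArF = tetrakis[3,5-bis(trifluoromethyl)phenyl]borate), H2 (50 bar), CH2Cl2, rt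
Reagents that add atoms: none
Why: Iridium-catalysed asymmetric hydrogenation of a 3-aryl-2H-chromene with a phosphine–oxazoline ligand is a known route to isoflavans; catalyst-controlled delivery of H2 to one face sets C3'' as R, and benzyl ethers and the lactol are untouched.

**Step 12**
Reactants: 19 (3R,4S)-7-(benzyloxy)-4-{4-(benzyloxy)-2-[(3R)-7-(benzyloxy)chroman-3-yl]-6-methoxyphenyl}-3-[2,3-bis(benzyloxy)-4-methoxyphenyl]chroman-2-ol
Product: 20 (3R,4S)-7-(benzyloxy)-4-{4-(benzyloxy)-2-[(3R)-7-(benzyloxy)chroman-3-yl]-6-methoxyphenyl}-3-[2,3-bis(benzyloxy)-4-methoxyphenyl]chromane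
Conditions: Et3SiH (4 equiv), BF3·OEt2 (1.5 equiv), CH2Cl2, −78 → −20 °C
Reagents that add atoms: none
Why: Ionic hydrogenation of the lactol through the cyclic oxocarbenium ion; the 3,4-trans relation is kept.

**Step 13**
Reactants: 20 (3R,4S)-7-(benzyloxy)-4-{4-(benzyloxy)-2-[(3R)-7-(benzyloxy)chroman-3-yl]-6-methoxyphenyl}-3-[2,3-bis(benzyloxy)-4-methoxyphenyl]chromane
Product: 21 (3R,4S)-3-(2,3-dihydroxy-4-methoxyphenyl)-4-{4-hydroxy-2-[(3R)-7-hydroxychroman-3-yl]-6-methoxyphenyl}chroman-7-ol (CNP0227211.1)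
Conditions: H2 (1 atm), 10% Pd/C, EtOAc/MeOH 1:1, rt
Reagents that add atoms: none
Why: Hydrogenolysis of the five benzyl aryl ethers; the chroman C–O bonds are not benzylic and the diarylmethine C4–H is inert, so no stereocentre is touched.

**Compound list**
1 | 3-hydroxy-5-methoxybenzaldehyde | COc1cc(O)cc(C=O)c1 | starting material
2 | 2-bromo-5-hydroxy-3-methoxybenzaldehyde | COc1cc(O)cc(C=O)c1Br | intermediate
3 | 5-(benzyloxy)-2-bromo-3-methoxybenzaldehyde | COc1cc(OCc2ccccc2)cc(C=O)c1Br | intermediate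
4 | 5-(benzyloxy)-2-bromo-1-ethynyl-3-methoxybenzene | COc1cc(OCc2ccccc2)cc(C#C)c1Br | intermediate
5 | {1-[5-(benzyloxy)-2-bromo-3-methoxyphenyl]ethenyl}bis(2-methylpropyl)alumane | COc1cc(OCc2ccccc2)cc(C(=C)[Al](CC(C)C)CC(C)C)c1Br | intermediate
6 | 5-(benzyloxy)-2-bromo-1-(1-bromoethenyl)-3-methoxybenzene | COc1cc(OCc2ccccc2)cc(C(Br)=C)c1Br | intermediate
7 | 4-(benzyloxy)-2-hydroxybenzaldehyde | O=Cc1ccc(OCc2ccccc2)cc1O | starting material
8 | tert-butyl 5-(benzyloxy)-2-formylphenyl carbonate | CC(C)(C)OC(=O)Oc1cc(OCc2ccccc2)ccc1C=O | intermediate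
9 | 2,3-dihydroxy-4-methoxybenzaldehyde | COc1ccc(C=O)c(O)c1O | starting material
10 | 2,3-bis(benzyloxy)-4-methoxybenzaldehyde | COc1ccc(C=O)c(OCc2ccccc2)c1OCc1ccccc1 | intermediate
11 | 2,3-bis(benzyloxy)-4-methoxy-1-(2-methoxyethenyl)benzene (E/Z mixture, geometry not defined) | COC=Cc1ccc(OC)c(OCc2ccccc2)c1OCc1ccccc1 | intermediate
12 | [2,3-bis(benzyloxy)-4-methoxyphenyl]acetaldehyde | O=CCc1ccc(OC)c(OCc2ccccc2)c1OCc1ccccc1 | intermediate
13 | (R)-2-[diphenyl(trimethylsilyloxy)methyl]pyrrolidine | C[Si](C)(C)OC(c1ccccc1)(c1ccccc1)[C@H]1CCCN1 | starting material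
14 | (R)-1-{(E)-2-[2,3-bis(benzyloxy)-4-methoxyphenyl]ethenyl}-2-[diphenyl(trimethylsilyloxy)methyl]pyrrolidine | COc1ccc(/C=C/N2CCC[C@@H]2C(O[Si](C)(C)C)(c2ccccc2)c2ccccc2)c(OCc2ccccc2)c1OCc1ccccc1 | intermediate
15 | [4-(benzyloxy)-2-(1-lithioethenyl)-6-methoxyphenyl]lithium | COc1cc(OCc2ccccc2)cc(C([Li])=C)c1[Li] | intermediate
16 | hub bis(o-quinone methide): 3-(benzyloxy)-6-methylidenecyclohexa-2,4-dien-1-one units joined through the methylidene carbon to hub C1 and through a 2-propenylidene chain to hub C6 | COc1cc(OCc2ccccc2)cc(C(=C)C=C2C=CC(OCc3ccccc3)=CC2=O)c1C=C1C=CC(OCc2ccccc2)=CC1=O | intermediate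
17 | (3R,4S)-2-pyrrolidinyl aminal of 18 (C2 not assigned; pyrrolidine as in 13) | COc1ccc([C@@H]2C(N3CCC[C@@H]3C(O[Si](C)(C)C)(c3ccccc3)c3ccccc3)Oc3cc(OCc4ccccc4)ccc3[C@H]2c2c(OC)cc(OCc3ccccc3)cc2C2=Cc3ccc(OCc4ccccc4)cc3OC2)c(OCc2ccccc2)c1OCc1ccccc1 | intermediate
18 | (3R,4S)-7-(benzyloxy)-4-{4-(benzyloxy)-2-[7-(benzyloxy)-2H-chromen-3-yl]-6-methoxyphenyl}-3-[2,3-bis(benzyloxy)-4-methoxyphenyl]chroman-2-ol (anomer mixture) | COc1ccc([C@@H]2C(O)Oc3cc(OCc4ccccc4)ccc3[C@H]2c2c(OC)cc(OCc3ccccc3)cc2C2=Cc3ccc(OCc4ccccc4)cc3OC2)c(OCc2ccccc2)c1OCc1ccccc1 | intermediate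
19 | (3R,4S)-7-(benzyloxy)-4-{4-(benzyloxy)-2-[(3R)-7-(benzyloxy)chroman-3-yl]-6-methoxyphenyl}-3-[2,3-bis(benzyloxy)-4-methoxyphenyl]chroman-2-ol (anomer mixture) | COc1ccc([C@@H]2C(O)Oc3cc(OCc4ccccc4)ccc3[C@H]2c2c(OC)cc(OCc3ccccc3)cc2[C@@H]2COc3cc(OCc4ccccc4)ccc3C2)c(OCc2ccccc2)c1OCc1ccccc1 | intermediate
20 | (3R,4S)-7-(benzyloxy)-4-{4-(benzyloxy)-2-[(3R)-7-(benzyloxy)chroman-3-yl]-6-methoxyphenyl}-3-[2,3-bis(benzyloxy)-4-methoxyphenyl]chromane | COc1ccc([C@@H]2COc3cc(OCc4ccccc4)ccc3[C@H]2c2c(OC)cc(OCc3ccccc3)cc2[C@@H]2COc3cc(OCc4ccccc4)ccc3C2)c(OCc2ccccc2)c1OCc1ccccc1 | intermediate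
21 | (3R,4S)-3-(2,3-dihydroxy-4-methoxyphenyl)-4-{4-hydroxy-2-[(3R)-7-hydroxychroman-3-yl]-6-methoxyphenyl}chroman-7-ol | COc1ccc([C@@H]2COc3cc(O)ccc3[C@H]2c2c(OC)cc(O)cc2[C@@H]2COc3cc(O)ccc3C2)c(O)c1O | target

**Totals**
Total step count: 13. Longest linear sequence: 8 steps (1 → 2 → 3 → 4 → 6 → 18 → 19 → 20 → 21; the branch from 9 is also 8).

**Steps most likely to fail**

Step 10. Risks: the enamine may intercept the vinyl o-quinone methide before it electrocyclises; the crowded aryl o-quinone methide (2,6-disubstituted hub) may react slowly with the bulky enamine; the double lithiation demands exact stoichiometry. Fallback, from 6 back to 18, building the two pyran rings one after the other: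
- A Nozaki–Hiyama–Kishi coupling of 6 with 7 (CrCl2, NiCl2 cat., DMF), which activates only the alkenyl bromide, gives the allylic alcohol 5-(benzyloxy)-2-{2-[5-(benzyloxy)-2-bromo-3-methoxyphenyl]-1-hydroxyprop-2-en-1-yl}phenol F1.
- PPTS in toluene at 60 °C dehydrates it through the vinyl o-quinone methide to 7-(benzyloxy)-3-[5-(benzyloxy)-2-bromo-3-methoxyphenyl]-2H-chromene F2.
- Br/Li exchange with t-BuLi gives [4-(benzyloxy)-2-(7-(benzyloxy)-2H-chromen-3-yl)-6-methoxyphenyl]lithium F3, which adds to one equivalent of 8.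
- MgBr2·OEt2 then releases the mono o-quinone methide 3-(benzyloxy)-6-{[4-(benzyloxy)-2-(7-(benzyloxy)-2H-chromen-3-yl)-6-methoxyphenyl]methylidene}cyclohexa-2,4-dien-1-one F4, which 14 captures to give aminal 17 and, after hydrolysis, 18.

Step 11. Risks: the trisubstituted alkene sits next to the very bulky, chiral unit 1, so conversion may be low and catalyst control may be eroded (matched/mismatched). Fallback, from 6 back to 19, hydrogenating before unit 1 exists:
- Chromene F2 (made from 6 through F1 as above) is hydrogenated with the same iridium catalyst at this unhindered stage to (3R)-7-(benzyloxy)-3-[5-(benzyloxy)-2-bromo-3-methoxyphenyl]chromane F5.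
- Br/Li exchange gives {4-(benzyloxy)-2-[(3R)-7-(benzyloxy)chroman-3-yl]-6-methoxyphenyl}lithium F6, which adds to 8.
- MgBr2·OEt2 releases the o-quinone methide 3-(benzyloxy)-6-({4-(benzyloxy)-2-[(3R)-7-(benzyloxy)chroman-3-yl]-6-methoxyphenyl}methylidene)cyclohexa-2,4-dien-1-one F7.
- Capture by 14 gives the 2-pyrrolidinyl aminal of 19 F8, and hydrolysis gives 19.

Step 4. Risks: the nickel hydride catalyst may reduce the aryl bromide, or i-Bu2AlH may deprotonate the alkyne instead of adding. Fallback, from 3 back to 6, through the methyl ketone: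
- MeMgBr (THF, 0 °C) gives 1-[5-(benzyloxy)-2-bromo-3-methoxyphenyl]ethan-1-ol F9.
- Dess–Martin periodinane gives 1-[5-(benzyloxy)-2-bromo-3-methoxyphenyl]ethan-1-one F10.
- Preformed (PhO)3P/Br2, then Et3N (CH2Cl2, −60 °C → rt), converts the enolisable ketone into vinyl bromide 6 without free bromine meeting the arene.

**Further compounds**
F1 | step 10 | 5-(benzyloxy)-2-{2-[5-(benzyloxy)-2-bromo-3-methoxyphenyl]-1-hydroxyprop-2-en-1-yl}phenol (racemic) | COc1cc(OCc2ccccc2)cc(C(=C)C(O)c2ccc(OCc3ccccc3)cc2O)c1Br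
F2 | step 10 | 7-(benzyloxy)-3-[5-(benzyloxy)-2-bromo-3-methoxyphenyl]-2H-chromene | COc1cc(OCc2ccccc2)cc(C2=Cc3ccc(OCc4ccccc4)cc3OC2)c1Br
F3 | step 10 | [4-(benzyloxy)-2-(7-(benzyloxy)-2H-chromen-3-yl)-6-methoxyphenyl]lithium | COc1cc(OCc2ccccc2)cc(C2=Cc3ccc(OCc4ccccc4)cc3OC2)c1[Li]
F4 | step 10 | 3-(benzyloxy)-6-{[4-(benzyloxy)-2-(7-(benzyloxy)-2H-chromen-3-yl)-6-methoxyphenyl]methylidene}cyclohexa-2,4-dien-1-one | COc1cc(OCc2ccccc2)cc(C2=Cc3ccc(OCc4ccccc4)cc3OC2)c1C=C1C=CC(OCc2ccccc2)=CC1=O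
F5 | step 11 | (3R)-7-(benzyloxy)-3-[5-(benzyloxy)-2-bromo-3-methoxyphenyl]chromane | COc1cc(OCc2ccccc2)cc([C@@H]2COc3cc(OCc4ccccc4)ccc3C2)c1Br
F6 | step 11 | {4-(benzyloxy)-2-[(3R)-7-(benzyloxy)chroman-3-yl]-6-methoxyphenyl}lithium | COc1cc(OCc2ccccc2)cc([C@@H]2COc3cc(OCc4ccccc4)ccc3C2)c1[Li]
F7 | step 11 | 3-(benzyloxy)-6-({4-(benzyloxy)-2-[(3R)-7-(benzyloxy)chroman-3-yl]-6-methoxyphenyl}methylidene)cyclohexa-2,4-dien-1-one | COc1cc(OCc2ccccc2)cc([C@@H]2COc3cc(OCc4ccccc4)ccc3C2)c1C=C1C=CC(OCc2ccccc2)=CC1=O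
F8 | step 11 | (3R,4S)-2-pyrrolidinyl aminal of 19 (C2 not assigned; pyrrolidine as in 13) | COc1ccc([C@@H]2C(N3CCC[C@@H]3C(O[Si](C)(C)C)(c3ccccc3)c3ccccc3)Oc3cc(OCc4ccccc4)ccc3[C@H]2c2c(OC)cc(OCc3ccccc3)cc2[C@@H]2COc3cc(OCc4ccccc4)ccc3C2)c(OCc2ccccc2)c1OCc1ccccc1
F9 | step 4 | 1-[5-(benzyloxy)-2-bromo-3-methoxyphenyl]ethan-1-ol (racemic) | COc1cc(OCc2ccccc2)cc(C(C)O)c1Br
F10 | step 4 | 1-[5-(benzyloxy)-2-bromo-3-methoxyphenyl]ethan-1-one | COc1cc(OCc2ccccc2)cc(C(C)=O)c1Br
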